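We begin at the early minutes of the flasks below and follow them to the last reading.

| flask | starting material | catalyst | time |
|---|---|---|---|
| midnight | 1.00 M | 0.0200 M |  |
| noon | 1.00 M | 0.0600 M |  |
| dusk | 1.50 M | 0.0200 M |  |
| spring | 0.400 M | 0.0200 M | 72 min |

| run | time / min | [product] / M |
|---|---|---|
| midnight run | 9.0 | 0.109 |
| midnight run | 18 | 0.199 |
| midnight run | 27 | 0.271 |
| midnight run | 36 | 0.337 |
| midnight run | 45 | 0.379 |
| midnight run | 54 | 0.424 |
| midnight run | 63 | 0.461 |
| midnight run | 72 | 0.488 |
| noon run | 9.0 | 0.232 |
| noon run | 18 | 0.400 |
| noon run | 27 | 0.509 |
| noon run | 36 | 0.589 |
| noon run | 45 | 0.647 |
| noon run | 54 | 0.697 |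
| noon run | 63 | 0.737 |
| noon run | 72 | 0.770 |
| dusk run | 9.0 | 0.145 |
| dusk run | 18 | 0.270 |
| dusk run | 27 | 0.365 |
| dusk run | 36 | 0.439 |
| dusk run | 45 | 0.502 |
| dusk run | 54 | 0.563 |
| dusk run | 63 | 0.613 |
| dusk run | 72 | 0.654 |

(standard deviation of a reading: 0.003 M)

1. apparent order in [catalyst] of the starting rate, round the charge of the midnight run (the rate where two percent of its starting material have turned into product)
2. apparent order in [starting material] of the starting rate, round the charge of the midnight run (the rate where two percent of its starting material have turned into product) (one fixed amount of product, the same in the runs compared)
3. product in the spring run at 72 min, as a share of the starting material charged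

- Overall: starting material -> product, with catalyst as catalyst.
- Constant volume, constant temperature.
- Bound and free are read together.
- An order is taken over about fifteen percent of the charge, up and down.

To see those minutes clearly we must first take out the later slowing, so we read it from the dusk run. Product made between 9.0 min and 27 min, per starting material left at the middle reading, stands 1.74 times as high as between 54 min and 72 min, while c(product) at those middles goes from 0.270 M to 0.613 M. Our own guess is product inhibition, with the rate going as c(starting material)·h/(h + c(product)). The ratio then gives a reading of h = 0.191 M, the hold point: the c(product) at which the rate per starting material is half its unhindered value.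

Summed over a run, this law gives a clock, (1 + c(charge)/h)·ln(c(charge)/c(starting material)) − c(product)/h, which in our reckoning ticks evenly at a pace proportional to the catalyst charge. The midnight run reads 0.149 at 9.0 min and 1.62 at 72 min, a pace of 0.0233 min⁻¹, and running it back shows a lag of 2.61 min.

So we read the first instants as a catalyst still coming up to strength. At full pace the midnight run would make 0.0609 M in that time, and the reference amount is smaller, a third of it. In our reckoning, while active catalyst is still growing steadily, the rate at fixed product goes as the square root of catalyst times starting material, an order of 0.5 in each; once it has grown the order is 1. We therefore expect both orders near 0.7.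

In the middle, the midnight run stands at 0.199 M at 18 min, about the hold point. By 72 min our law has 71.8 % of its catalyst held. The spring run has the same catalyst charge and is asked at that same time, so it should show the same clock. Its charge is twice the hold point, and solving the clock gives 60.7 %.

The forecast gives 0.8 and 0.78, higher than our orders, and 59 %, with the ground “dusk at the same remaining starting material runs far slower than midnight, so product inhibits strongly”.

The flask gives 60.7 % for the spring run, with orders of 0.65 in catalyst and 0.66 in starting material.

    active catalyst + starting material → product + active catalyst (1.116 M⁻¹ min⁻¹)
    active catalyst + product ⇌ catalyst-product complex, settled at all times (4.860 M⁻¹)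
    catalyst → active catalyst (0.3276 min⁻¹)

At the reference amount the noon run, with 3.00 times the catalyst of the midnight run, goes 2.0 times as fast. The hold point then serves the dusk run, which has the catalyst charge of the midnight run: at half its charge the clock reads 2.21, which the midnight pace and lag turn into 97.5 min, and the dusk run reaches that point at 95.4 min.

All runs stem from a simulated flask with constants of no real substance; scatter was added.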